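**Plan**
1. Retrosynthetic cuts: the O-benzyl and O-silyl groups; the C2–C3 bond of the 2,3-dihydrobenzofuran (ring closure); the aryl ether bond O1–C2; at the diarylmethine carbon, the bond to catechin C8 and the bond to the CH2 carbon (both made on boron).
2. Forward: (+)-catechin is benzylated and brominated at C8; a pinanediol arylboronate is homologated to an α-chloro boronate, arylated by the 8-lithiocatechin, extended by CH2 and oxidised to a 2,2-diarylethanol; Mitsunobu etherification with a bis-silylated phloroglucinaldehyde, tosylhydrazone formation, cobalt-carbene closure of the dihydrofuran ring, desilylation, hydrogenolysis.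
3. Stereochemistry: flavan C2/C3 come from (+)-catechin; the (R)-diarylmethine comes from the (+)-pinanediol-directed homologation followed by aryl migration with inversion; C2 (S) of the dihydrobenzofuran is set in the ring closure under control of the neighbouring diarylmethine.
4. Enabling feature: in the ether precursor the O1–C2H2 group and the formyl-derived carbon C3 sit on the adjacent ring-A carbons C7a and C3a. A carbene at C3 therefore reaches a C2–H through a six-membered transition state, O1 weakens that C–H, and closure gives the five-membered ring O1–C2–C3–C3a–C7a. The other ortho oxygen (on C4) carries silicon and offers no such C–H.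
5. Helpers: the aldehyde oxidation level at C3 (as tosylhydrazone, lost as N2 and sulfinate in the key step) and the two silyl groups (removed in step 12).

Key step: step 11

Remark: the target is read as a (2S)-2,3-dihydrobenzofuran-4,6-diol whose C2 carries an (R)-diarylmethine bound to C8 of (+)-catechin (2R,3S); (+)-catechin, [3,4-bis(benzyloxy)phenyl]boronic acid, (+)-pinanediol and 2,4,6-trihydroxybenzaldehyde are taken as commercial, and (+)-pinanediol boronates are assumed to show their usual sense of induction in the dichloromethyllithium homologation.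

Abbreviations in names: ArB = 3,4-bis(benzyloxy)phenyl; Cat = (2R,3S)-3,5,7-tris(benzyloxy)-2-[3,4-bis(benzyloxy)phenyl]-3,4-dihydro-2H-chromen-8-yl (the 8-yl group of penta-O-benzyl-(+)-catechin).

**Route**

Step 1
Reactants: 1 (+)-catechin
Product: 2 5,7,3′,4′-tetra-O-benzyl-(+)-catechin
Conditions: BnBr (4.4 equiv), K2CO3, DMF, 0 °C → rt, argon
Reagents that add atoms: benzyl bromide, BrCc1ccccc1
Why: Williamson O-benzylation; the four phenols are far more acidic than the secondary 3-OH, so carbonate base should alkylate only the phenolic oxygens and leave C2 and C3 untouched.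

Step 2
Reactants: 2 5,7,3′,4′-tetra-O-benzyl-(+)-catechin
Product: 3 3,5,7,3′,4′-penta-O-benzyl-(+)-catechin
Conditions: NaH, BnBr, DMF, 0 °C → rt
Reagents that add atoms: benzyl bromide, BrCc1ccccc1
Why: Williamson etherification of the remaining secondary alcohol as its sodium alkoxide; with every phenol capped, base-induced ring opening and epimerisation at C2 are not possible.

Step 3
Reactants: 3 3,5,7,3′,4′-penta-O-benzyl-(+)-catechin
Product: 4 8-bromo-3,5,7,3′,4′-penta-O-benzyl-(+)-catechin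
Conditions: NBS (1.0 equiv), CH2Cl2, −78 °C → 0 °C
Reagents that add atoms: N-bromosuccinimide, O=C1CCC(=O)N1Br
Why: electrophilic aromatic bromination; C8 is the most nucleophilic position of the benzylated ring A of flavan-3-ols, so one equivalent of NBS at low temperature should brominate there and fix the later point of attachment.

Step 4
Reactants: 5 [3,4-bis(benzyloxy)phenyl]boronic acid; 6 (+)-pinanediol [(1S,2S,3R,5S)-2,6,6-trimethylbicyclo[3.1.1]heptane-2,3-diol]
Product: 7 (+)-pinanediol [3,4-bis(benzyloxy)phenyl]boronate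
Conditions: Et2O, rt; concentration from toluene
Reagents that add atoms: none
Why: condensation of a boronic acid with a cis-1,2-diol to a stable dioxaborolane, which installs the chiral director on boron.

Step 5
Reactants: 7 (+)-pinanediol [3,4-bis(benzyloxy)phenyl]boronate
Product: 9 (+)-pinanediol [(S)-chloro(ArB)methyl]boronate, via lithium dichloromethyl borate complex 8 (not isolated)
Conditions: CH2Cl2, n-BuLi, THF, −100 °C; then ZnCl2, −100 °C → rt
Reagents that add atoms: dichloromethane, ClCCl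
Why: Matteson asymmetric homologation, in which LiCHCl2 adds to boron and the aryl group migrates with loss of the chloride selected by the (+)-pinanediol ring, which should give the (S)-α-chloro boronate, while ZnCl2 promotes the shift and binds the free chloride that would otherwise epimerise the benzylic centre.

Step 6
Reactants: 4 8-bromo-3,5,7,3′,4′-penta-O-benzyl-(+)-catechin; 9 (+)-pinanediol [(S)-chloro(ArB)methyl]boronate
Product: 12 (+)-pinanediol [(R)-(ArB)(Cat)methyl]boronate, via 8-lithio-penta-O-benzylcatechin 10 (not isolated), via lithium diorganoborate complex 11 (not isolated)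
Conditions: 4, t-BuLi (2 equiv), THF, −78 °C; then 9, −78 °C → rt
Reagents that add atoms: none
Why: bromine–lithium exchange gives the C8 aryllithium, which adds to boron, and the borate undergoes the Matteson-type 1,2-migration of the catechin aryl group anti to the leaving chloride, so the (S)-chloride is converted with inversion into the (R)-diarylmethine and the link to C8 is fixed by the position of the bromine.

Step 7
Reactants: 12 (+)-pinanediol [(R)-(ArB)(Cat)methyl]boronate
Product: 15 (2R)-2-(ArB)-2-(Cat)ethanol, via lithium chloromethyl borate complex 13 (not isolated), via homologated pinanediol 2,2-diarylethylboronate 14 (not isolated)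
Conditions: BrCH2Cl, n-BuLi, THF, −78 °C → rt; then NaOH, H2O2, THF/H2O, 0 °C
Reagents that add atoms: bromochloromethane, ClCBr; hydrogen peroxide, OO
Why: Matteson homologation with LiCH2Cl (1,2-shift of the diarylmethyl group with retention) followed by stereoretentive oxidation of the primary C–B bond, neither of which touches the diarylmethine configuration.

Step 8
Reactants: 16 2,4,6-trihydroxybenzaldehyde
Product: 17 2-hydroxy-4,6-bis(triisopropylsilyloxy)benzaldehyde
Conditions: TIPSCl (2.1 equiv), imidazole, DMF, 0 °C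
Reagents that add atoms: chlorotriisopropylsilane, CC(C)[Si](Cl)(C(C)C)C(C)C
Why: phenol silylation at the para and one ortho oxygen; the last ortho OH is held in a hydrogen bond to the formyl oxygen and should remain free, and the O–Si groups place no C–H next to oxygen for the later carbene.

Step 9
Reactants: 15 (2R)-2-(ArB)-2-(Cat)ethanol; 17 2-hydroxy-4,6-bis(triisopropylsilyloxy)benzaldehyde
Product: 18 2-[(2R)-2-(ArB)-2-(Cat)ethoxy]-4,6-bis(triisopropylsilyloxy)benzaldehyde
Conditions: PPh3, DIAD, toluene, 0 °C → rt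
Reagents that add atoms: none
Why: Mitsunobu etherification of a primary alcohol with an acidic, chelated phenol; substitution occurs at CH2 and leaves the stereocentre intact, and the non-polar solvent and low temperature should disfavour participation of the electron-rich aryl groups.

Step 10
Reactants: 18 2-[(2R)-2-(ArB)-2-(Cat)ethoxy]-4,6-bis(triisopropylsilyloxy)benzaldehyde
Product: 19 (E)-N-tosylhydrazone of aldehyde 18
Conditions: TsNHNH2 (1.05 equiv), THF/MeOH, 50 °C
Reagents that add atoms: 4-methylbenzenesulfonohydrazide, Cc1ccc(cc1)S(=O)(=O)NN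
Why: condensation of the aldehyde with tosylhydrazide gives the bench-stable carbene precursor without affecting silyl or benzyl ethers.

Step 11
Reactants: 19 (E)-N-tosylhydrazone of aldehyde 18
Product: 21 (2S)-2-[(R)-(ArB)(Cat)methyl]-4,6-bis(triisopropylsilyloxy)-2,3-dihydrobenzofuran, via aryldiazomethane 20 (not isolated)
Conditions: Co(TPP) (5 mol %), Cs2CO3, toluene, 60 °C
Reagents that add atoms: none
Why: Base releases diazo compound 20 from the hydrazone (Bamford–Stevens); Co(TPP) (cobalt tetraphenylporphyrin, divalent cobalt) takes it up with loss of N2 as a trivalent-cobalt carbene radical centred on the benzylic carbon C3, this radical abstracts a hydrogen from the O1–CH2 carbon through a six-membered transition state (1,5-HAT), and the resulting α-aryloxyalkyl radical at C2 displaces cobalt from C3, forming the C2–C3 bond and returning the catalyst. The closest known reactions are the cobalt-porphyrin-catalysed cyclisation of ortho-aminoaryl tosylhydrazones to indolines (the same 1,5-HAT and radical substitution next to a heteroatom) and the 1,5-C–H insertion of ortho-alkoxyaryl carbenes, thermal or rhodium-catalysed, to 2,3-dihydrobenzofurans. The dihydrofuran ring O1–C2–C3–C3a–C7a closes in a 5-exo-tet radical substitution at the cobalt-bound carbon. The new stereocentre C2 is controlled by the adjacent (R)-diarylmethine: in the conformer that places its C–H in the plane of the radical next to O1 (least allylic 1,3-strain) the catechin-8-yl group covers one face, and bond formation on the other face should give 2S. The step needs 1,5- over 1,6-hydrogen abstraction and ring closure over carbene dimerisation; the first is secured by the O1-activated, unhindered CH2 (the only 1,6 C–H is the shielded diarylmethine C–H, and the second ortho oxygen bears silicon), the second by slow release of 20 at low stationary concentration.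

Step 12
Reactants: 21 (2S)-2-[(R)-(ArB)(Cat)methyl]-4,6-bis(triisopropylsilyloxy)-2,3-dihydrobenzofuran
Product: 22 (2S)-2-[(R)-(ArB)(Cat)methyl]-2,3-dihydrobenzofuran-4,6-diol
Conditions: TBAF, AcOH, THF, 0 °C
Reagents that add atoms: none
Why: fluoride-mediated cleavage of the two aryl silyl ethers, with acetic acid buffering the phenoxides; benzyl ethers and both stereocentres of the new ring are inert.

Step 13
Reactants: 22 (2S)-2-[(R)-(ArB)(Cat)methyl]-2,3-dihydrobenzofuran-4,6-diol
Product: 23 target CNP0280971.2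
Conditions: H2 (1 atm), Pd(OH)2/C, THF/MeOH, rt; filtration under argon
Reagents that add atoms: none
Why: catalytic hydrogenolysis of all seven benzyl ethers; the cyclic benzylic C2–O1 bond of the flavan and the dihydrobenzofuran ring should survive at ambient pressure and temperature.

**Compound list**
1 | (+)-catechin, (2R,3S) | Oc1cc(O)c2c(c1)O[C@H](c1ccc(O)c(O)c1)[C@@H](O)C2 | starting material
2 | 5,7,3′,4′-tetra-O-benzyl-(+)-catechin | c1c(OCc2ccccc2)cc(OCc2ccccc2)c2c1O[C@H](c1ccc(OCc3ccccc3)c(OCc3ccccc3)c1)[C@@H](O)C2 | intermediate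
3 | 3,5,7,3′,4′-penta-O-benzyl-(+)-catechin | c1c(OCc2ccccc2)cc(OCc2ccccc2)c2c1O[C@H](c1ccc(OCc3ccccc3)c(OCc3ccccc3)c1)[C@@H](OCc1ccccc1)C2 | intermediate
4 | 8-bromo-3,5,7,3′,4′-penta-O-benzyl-(+)-catechin | Brc1c(OCc2ccccc2)cc(OCc2ccccc2)c2c1O[C@H](c1ccc(OCc3ccccc3)c(OCc3ccccc3)c1)[C@@H](OCc1ccccc1)C2 | intermediate
5 | [3,4-bis(benzyloxy)phenyl]boronic acid | OB(O)c1ccc(OCc2ccccc2)c(OCc2ccccc2)c1 | starting material
6 | (+)-pinanediol, (1S,2S,3R,5S) | C[C@@]1(O)[C@H](O)C[C@@H]2C[C@H]1C2(C)C | starting material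
7 | (+)-pinanediol [3,4-bis(benzyloxy)phenyl]boronate | C[C@@]1(OB(c4ccc(OCc5ccccc5)c(OCc5ccccc5)c4)O2)[C@H]2C[C@@H]3C[C@H]1C3(C)C | intermediate
8 | lithium aryl(dichloromethyl)borate complex of 7 | [Li+].C[C@@]1(O[B-](C(Cl)Cl)(c4ccc(OCc5ccccc5)c(OCc5ccccc5)c4)O2)[C@H]2C[C@@H]3C[C@H]1C3(C)C | intermediate
9 | (+)-pinanediol [(S)-chloro[3,4-bis(benzyloxy)phenyl]methyl]boronate | C[C@@]1(OB([C@H](Cl)c4ccc(OCc5ccccc5)c(OCc5ccccc5)c4)O2)[C@H]2C[C@@H]3C[C@H]1C3(C)C | intermediate
10 | 8-lithio-3,5,7,3′,4′-penta-O-benzyl-(+)-catechin | [Li]c1c(OCc2ccccc2)cc(OCc2ccccc2)c2c1O[C@H](c1ccc(OCc3ccccc3)c(OCc3ccccc3)c1)[C@@H](OCc1ccccc1)C2 | intermediate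
11 | lithium borate complex from 10 and 9 (boron bears the catechin-8-yl and the (S)-chloro(aryl)methyl groups) | [Li+].C[C@@]1(O[B-]([C@H](Cl)c4ccc(OCc5ccccc5)c(OCc5ccccc5)c4)(c4c(OCc5ccccc5)cc(OCc5ccccc5)c5c4O[C@H](c4ccc(OCc6ccccc6)c(OCc6ccccc6)c4)[C@@H](OCc4ccccc4)C5)O2)[C@H]2C[C@@H]3C[C@H]1C3(C)C | intermediate
12 | (+)-pinanediol [(R)-(ArB)(Cat)methyl]boronate | C[C@@]1(OB([C@H](c4ccc(OCc5ccccc5)c(OCc5ccccc5)c4)c4c(OCc5ccccc5)cc(OCc5ccccc5)c5c4O[C@H](c4ccc(OCc6ccccc6)c(OCc6ccccc6)c4)[C@@H](OCc4ccccc4)C5)O2)[C@H]2C[C@@H]3C[C@H]1C3(C)C | intermediate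
13 | lithium chloromethyl borate complex of 12 | [Li+].C[C@@]1(O[B-](CCl)([C@H](c4ccc(OCc5ccccc5)c(OCc5ccccc5)c4)c4c(OCc5ccccc5)cc(OCc5ccccc5)c5c4O[C@H](c4ccc(OCc6ccccc6)c(OCc6ccccc6)c4)[C@@H](OCc4ccccc4)C5)O2)[C@H]2C[C@@H]3C[C@H]1C3(C)C | intermediate
14 | (+)-pinanediol [(2R)-2-(ArB)-2-(Cat)ethyl]boronate | C[C@@]1(OB(C[C@H](c4ccc(OCc5ccccc5)c(OCc5ccccc5)c4)c4c(OCc5ccccc5)cc(OCc5ccccc5)c5c4O[C@H](c4ccc(OCc6ccccc6)c(OCc6ccccc6)c4)[C@@H](OCc4ccccc4)C5)O2)[C@H]2C[C@@H]3C[C@H]1C3(C)C | intermediate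
15 | (2R)-2-[3,4-bis(benzyloxy)phenyl]-2-(Cat)ethanol | OC[C@H](c1ccc(OCc2ccccc2)c(OCc2ccccc2)c1)c1c(OCc2ccccc2)cc(OCc2ccccc2)c2c1O[C@H](c1ccc(OCc3ccccc3)c(OCc3ccccc3)c1)[C@@H](OCc1ccccc1)C2 | intermediate
16 | 2,4,6-trihydroxybenzaldehyde | O=Cc1c(O)cc(O)cc1O | starting material
17 | 2-hydroxy-4,6-bis(triisopropylsilyloxy)benzaldehyde | O=Cc1c(O)cc(O[Si](C(C)C)(C(C)C)C(C)C)cc1O[Si](C(C)C)(C(C)C)C(C)C | intermediate
18 | 2-[(2R)-2-(ArB)-2-(Cat)ethoxy]-4,6-bis(triisopropylsilyloxy)benzaldehyde | CC(C)[Si](C(C)C)(C(C)C)Oc1cc(O[Si](C(C)C)(C(C)C)C(C)C)c(C=O)c(c1)OC[C@H](c1ccc(OCc2ccccc2)c(OCc2ccccc2)c1)c1c(OCc2ccccc2)cc(OCc2ccccc2)c2c1O[C@H](c1ccc(OCc3ccccc3)c(OCc3ccccc3)c1)[C@@H](OCc1ccccc1)C2 | intermediate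
19 | (E)-N-tosylhydrazone of 18 | CC(C)[Si](C(C)C)(C(C)C)Oc1cc(O[Si](C(C)C)(C(C)C)C(C)C)c(/C=N/NS(=O)(=O)c2ccc(C)cc2)c(c1)OC[C@H](c1ccc(OCc2ccccc2)c(OCc2ccccc2)c1)c1c(OCc2ccccc2)cc(OCc2ccccc2)c2c1O[C@H](c1ccc(OCc3ccccc3)c(OCc3ccccc3)c1)[C@@H](OCc1ccccc1)C2 | intermediate
20 | aryldiazomethane from 19 (CH=N2 in place of CH=N–NHTs) | CC(C)[Si](C(C)C)(C(C)C)Oc1cc(O[Si](C(C)C)(C(C)C)C(C)C)c(C=[N+]=[N-])c(c1)OC[C@H](c1ccc(OCc2ccccc2)c(OCc2ccccc2)c1)c1c(OCc2ccccc2)cc(OCc2ccccc2)c2c1O[C@H](c1ccc(OCc3ccccc3)c(OCc3ccccc3)c1)[C@@H](OCc1ccccc1)C2 | intermediate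
21 | (2S)-2-[(R)-(ArB)(Cat)methyl]-4,6-bis(triisopropylsilyloxy)-2,3-dihydrobenzofuran | CC(C)[Si](C(C)C)(C(C)C)Oc1cc(O[Si](C(C)C)(C(C)C)C(C)C)c2c(c1)O[C@H]([C@H](c1ccc(OCc3ccccc3)c(OCc3ccccc3)c1)c1c(OCc3ccccc3)cc(OCc3ccccc3)c3c1O[C@H](c1ccc(OCc4ccccc4)c(OCc4ccccc4)c1)[C@@H](OCc1ccccc1)C3)C2 | intermediate
22 | (2S)-2-[(R)-(ArB)(Cat)methyl]-2,3-dihydrobenzofuran-4,6-diol | Oc1cc(O)c2c(c1)O[C@H]([C@H](c1ccc(OCc3ccccc3)c(OCc3ccccc3)c1)c1c(OCc3ccccc3)cc(OCc3ccccc3)c3c1O[C@H](c1ccc(OCc4ccccc4)c(OCc4ccccc4)c1)[C@@H](OCc1ccccc1)C3)C2 | intermediate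
23 | CNP0280971.2: (2S)-2-[(R)-(3,4-dihydroxyphenyl)[(2R,3S)-2-(3,4-dihydroxyphenyl)-3,5,7-trihydroxy-3,4-dihydro-2H-chromen-8-yl]methyl]-2,3-dihydrobenzofuran-4,6-diol | Oc1cc(O)c2c(c1)O[C@H]([C@H](c1ccc(O)c(O)c1)c1c(O)cc(O)c3c1O[C@H](c1ccc(O)c(O)c1)[C@@H](O)C3)C2 | target

**Step count and risks**

Total step count: 13. Longest linear sequence: 10 steps (1, 2, 3, 6, 7, 9, 10, 11, 12, 13).

Steps most likely to fail:

Step 11. The carbene radical may abstract the doubly benzylic diarylmethine hydrogen (1,6) instead of the O–CH2 hydrogen, the diazo compound may dimerise to azine or stilbene, or facial control at C2 by the neighbouring stereocentre may be weak. Fallback: setting out from aldehyde 18, irradiation (λ ≥ 300 nm, benzene, rt) should trigger a Norrish–Yang cyclisation, in which the excited formyl oxygen abstracts the same O–CH2 hydrogen and the 1,5-biradical closes the same C2–C3 bond, giving the 3-hydroxy-2,3-dihydrobenzofuran F1. Ionic deoxygenation of its doubly activated benzylic hydroxyl (Et3SiH, BF3·OEt2, CH2Cl2, −78 °C) comes back to the route at 21; C2 epimers, if formed, are diastereomers and would be separated by chromatography.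

Step 6. The hindered aryllithium may deprotonate the α-chloro boronate instead of adding to boron, an oxygen of the borate may migrate in place of the aryl group, or the benzylic chloride may lose configuration before it is displaced. Fallback: setting out from bromide 4, the same lithiation followed by addition to commercial 1-[3,4-bis(benzyloxy)phenyl]ethanone should give the tertiary carbinol F2, and mild acid-catalysed dehydration (PPTS, toluene, 60 °C) the 1,1-diarylethene F3. Hydroboration with 9-BBN (THF, 65 °C) gives the alkylborane F4, and oxidation (NaOH, H2O2) gives alcohol 15 together with its diarylmethine epimer F5. The two are diastereomers because of the catechin unit and would be separated by chromatography; the route is rejoined at 15 without steps 5 to 7.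

Step 7. The congested boron of 12 may not take up the short-lived LiCH2Cl before it decomposes, or oxygen migration may compete with the shift of the bulky diarylmethyl group. Fallback: setting out from 12, Zweifel olefination (vinylmagnesium bromide in excess, THF, −78 °C → rt; I2; NaOMe, MeOH) transfers the diarylmethyl group to carbon with retention and should give the 3,3-diarylpropene F6. Oxidative cleavage (OsO4 cat., NaIO4, 2,6-lutidine, dioxane/H2O) to the configurationally fragile aldehyde F7 and reduction in the same flask (NaBH4, 0 °C) come back to the route at 15.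

**Further compounds**
F1 | step 11 | 3-hydroxy derivative of 21 (C3 epimers; C2 and the diarylmethine arranged as in 21) | CC(C)[Si](C(C)C)(C(C)C)Oc1cc(O[Si](C(C)C)(C(C)C)C(C)C)c2c(c1)O[C@H]([C@H](c1ccc(OCc3ccccc3)c(OCc3ccccc3)c1)c1c(OCc3ccccc3)cc(OCc3ccccc3)c3c1O[C@H](c1ccc(OCc4ccccc4)c(OCc4ccccc4)c1)[C@@H](OCc1ccccc1)C3)C2O
F2 | step 6 | 1-(ArB)-1-(Cat)ethanol (both carbinol epimers) | CC(O)(c1ccc(OCc2ccccc2)c(OCc2ccccc2)c1)c1c(OCc2ccccc2)cc(OCc2ccccc2)c2c1O[C@H](c1ccc(OCc3ccccc3)c(OCc3ccccc3)c1)[C@@H](OCc1ccccc1)C2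
F3 | step 6 | 1-(ArB)-1-(Cat)ethene | C=C(c1ccc(OCc2ccccc2)c(OCc2ccccc2)c1)c1c(OCc2ccccc2)cc(OCc2ccccc2)c2c1O[C@H](c1ccc(OCc3ccccc3)c(OCc3ccccc3)c1)[C@@H](OCc1ccccc1)C2
F4 | step 6 | B-[2-(ArB)-2-(Cat)ethyl]-9-borabicyclo[3.3.1]nonane (both diarylmethine epimers) | C(B1C2CCCC1CCC2)C(c1ccc(OCc2ccccc2)c(OCc2ccccc2)c1)c1c(OCc2ccccc2)cc(OCc2ccccc2)c2c1O[C@H](c1ccc(OCc3ccccc3)c(OCc3ccccc3)c1)[C@@H](OCc1ccccc1)C2
F5 | step 6 | (2S)-2-(ArB)-2-(Cat)ethanol, the diarylmethine epimer of 15 | OC[C@@H](c1ccc(OCc2ccccc2)c(OCc2ccccc2)c1)c1c(OCc2ccccc2)cc(OCc2ccccc2)c2c1O[C@H](c1ccc(OCc3ccccc3)c(OCc3ccccc3)c1)[C@@H](OCc1ccccc1)C2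
F6 | step 7 | (3R)-3-(ArB)-3-(Cat)prop-1-ene | C=C[C@H](c1ccc(OCc2ccccc2)c(OCc2ccccc2)c1)c1c(OCc2ccccc2)cc(OCc2ccccc2)c2c1O[C@H](c1ccc(OCc3ccccc3)c(OCc3ccccc3)c1)[C@@H](OCc1ccccc1)C2
F7 | step 7 | (2R)-2-(ArB)-2-(Cat)acetaldehyde | O=C[C@H](c1ccc(OCc2ccccc2)c(OCc2ccccc2)c1)c1c(OCc2ccccc2)cc(OCc2ccccc2)c2c1O[C@H](c1ccc(OCc3ccccc3)c(OCc3ccccc3)c1)[C@@H](OCc1ccccc1)C2
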